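**Plan**

Retrosynthetic cuts:
- First the five O-benzyl and two O-tosyl groups are removed.
- The lower C3–OH goes back to the flavan-3-one and then to the 3-nitroflavan.
- Ring F is cut at lower C2–C3, leaving an ortho-(2-nitrovinyl)aryl 3,4,5-tris(benzyloxy)benzyl ether.
- The remaining cuts are lower C3–C4 (Henry), O1–CH2 (etherification), upper C4–lower C8 (Friedel–Crafts) and upper C2–ring B (1,4-addition).

Forward order: a chromone brings rings A and C, and ring B is added. Ring D arrives as 2,4,6-trihydroxybenzaldehyde, whose two free ring carbons are equivalent, so the C–C coupling has no 4→6/4→8 problem. Ring E is hung on O1 as an ordinary benzyl ether, and ring F closes last.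

Enabling feature: in ring F the C4 methylene and the benzylic ether carbon C2 are 1,5-related through C4a–C8a–O1. C4 can therefore be carried as the hydride-accepting end of a nitrovinyl group, and C2 as the hydride-donating OCH2 of the ring E benzyl ether. The flavanyl group on C8 of ring D, ortho to O1, presses that CH2 against C4, and the para oxygen of ring E stabilises the oxocarbenium ion.

Stereochemistry: upper C2 comes from a rhodium/(S)-bisphosphine 1,4-addition. Upper C4 comes from pseudoaxial attack on the flavan-4-yl cation, trans to ring B. Lower C2 and C3 are set together by a catalyst-controlled dynamic kinetic hydrogenation of the C2-labile flavan-3-one (2,3-cis).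

Key step: step 10

Remark: the SMILES is read as (2S,4R)-4',7-dihydroxyflavan joined through C4 to C8 of (2R,3R)-epigallocatechin (upper unit 2,4-trans, lower unit 2,3-cis). Rings A, B, C are the benzo, 4-hydroxyphenyl and pyran rings of the upper unit. Rings D, E, F are the benzo, pyrogallol and pyran rings of the lower unit. Lower-unit atoms keep flavan numbering from the start (O1, C2, C3, C4, O5, O7, C8).

**Step 1**
Reactants: 1 7-hydroxy-4H-chromen-4-one
Product: 2 7-(benzyloxy)-4H-chromen-4-one
Conditions: BnBr, K2CO3, acetone, reflux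
Reagents that add atoms: benzyl bromide BrCc1ccccc1
Why: Williamson ether synthesis on the acidic 7-OH, which leaves the chromone enone untouched under carbonate base.

**Step 2**
Reactants: 2 7-(benzyloxy)-4H-chromen-4-one; 3 4-(benzyloxy)phenylboronic acid
Product: 4 (2S)-7-(benzyloxy)-2-[4-(benzyloxy)phenyl]chroman-4-one
Conditions: 3 (1.5 equiv), [Rh(OH)(cod)]2 (1.5 mol %), (S)-MeO-F12-BIPHEP (3.3 mol %), toluene–H2O, rt
Reagents that add atoms: none
Why: Rhodium-catalysed asymmetric 1,4-addition of an arylboronic acid (Hayashi–Miyaura reaction), known for chromones under base-free conditions that avoid racemisation by retro-oxa-Michael opening; the (S)-biaryl bisphosphine should direct ring B to the face that gives (2S), by analogy with cyclic enones.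

**Step 3**
Reactants: 4 (2S)-7-(benzyloxy)-2-[4-(benzyloxy)phenyl]chroman-4-one
Product: 5 (2S,4S)-7-(benzyloxy)-2-[4-(benzyloxy)phenyl]chroman-4-ol (2,4-cis)
Conditions: NaBH4, THF–MeOH, 0 °C
Reagents that add atoms: none
Why: Borohydride reduction of a flavanone, in which hydride attacks C4 from the pseudoaxial side of the half-chair with ring B equatorial and gives the 2,4-cis (4S) alcohol; this centre is ionised again in step 4, so its configuration is not critical.

**Step 4**
Reactants: 5 (2S,4S)-7-(benzyloxy)-2-[4-(benzyloxy)phenyl]chroman-4-ol; 6 2,4,6-trihydroxybenzaldehyde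
Product: 8 3-[(2S,4R)-7-benzyloxy-2-(4-benzyloxyphenyl)chroman-4-yl]-2,4,6-trihydroxybenzaldehyde, via flavan-4-yl cation 7 (not isolated)
Conditions: 6 (3 equiv), TsOH·H2O (10 mol %), MeCN–CH2Cl2, −20 to 0 °C
Reagents that add atoms: none
Why: Acid-catalysed Friedel–Crafts alkylation of an acylphloroglucinol by a flavan-4-ol: cation 7 adopts a half-chair with ring B equatorial and is attacked along the pseudoaxial trajectory, which should give the 2,4-trans (4R) product under kinetic control, and because C3 and C5 of 6 are equivalent only one C-alkylation regioisomer can form.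

**Step 5**
Reactants: 8 3-[(2S,4R)-7-benzyloxy-2-(4-benzyloxyphenyl)chroman-4-yl]-2,4,6-trihydroxybenzaldehyde
Product: 9 3-[(2S,4R)-7-benzyloxy-2-(4-benzyloxyphenyl)chroman-4-yl]-2-hydroxy-4,6-bis(tosyloxy)benzaldehyde (O5 and O7 tosylated, O1–H free)
Conditions: TsCl (2.1 equiv), K2CO3, acetone, 0 °C to rt
Reagents that add atoms: p-toluenesulfonyl chloride Cc1ccc(S(=O)(=O)Cl)cc1
Why: Selective sulfonylation as in the known bis-protection of 3-alkylphloroglucinol aldehydes and ketones: the para, non-chelated O7–H reacts first and then the less hindered ortho O5–H, while O1–H, wedged between the flavanyl group and the formyl group and locked in the chelate, remains.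

**Step 6**
Reactants: 10 methyl 3,4,5-tris(benzyloxy)benzoate
Product: 11 [3,4,5-tris(benzyloxy)phenyl]methanol
Conditions: LiAlH4, THF, 0 °C
Reagents that add atoms: none
Why: Standard LiAlH4 reduction of a benzoate ester to the benzylic alcohol, benzyl ethers being inert.

**Step 7**
Reactants: 11 [3,4,5-tris(benzyloxy)phenyl]methanol
Product: 12 3,4,5-tris(benzyloxy)benzyl bromide
Conditions: PBr3, CH2Cl2, 0 °C
Reagents that add atoms: phosphorus tribromide BrP(Br)Br
Why: Routine conversion of an electron-rich benzylic alcohol into the bromide by displacement of its phosphite ester.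

**Step 8**
Reactants: 9 2-hydroxy-4,6-bis(tosyloxy)benzaldehyde bearing the flavanyl group; 12 3,4,5-tris(benzyloxy)benzyl bromide
Product: 13 3-[(2S,4R)-7-benzyloxy-2-(4-benzyloxyphenyl)chroman-4-yl]-4,6-bis(tosyloxy)-2-[3,4,5-tris(benzyloxy)benzyloxy]benzaldehyde
Conditions: K2CO3, n-Bu4NI (cat.), DMF, 40 °C
Reagents that add atoms: none
Why: Williamson etherification of the only free and acidified phenol (O1) with a reactive benzylic bromide, under carbonate base that aryl tosylates tolerate.

**Step 9**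
Reactants: 13 aldehyde with ring E benzyl ether on O1; 14 nitromethane
Product: 15 (E)-2-nitrovinyl analogue of 13 (CHO replaced by CH=CH–NO2)
Conditions: NH4OAc (cat.), 14 as solvent, 90 °C
Reagents that add atoms: none
Why: Henry (nitroaldol) condensation with dehydration in the same flask, routine for 2,6-dioxygenated benzaldehydes, giving the conjugated (E)-nitroalkene as the thermodynamic isomer.

**Step 10**
Reactants: 15 (E)-2-nitrovinyl aryl benzyl ether
Product: 17 (2S,4R)-7-benzyloxy-2-(4-benzyloxyphenyl)-4-{3-nitro-5,7-bis(tosyloxy)-2-[3,4,5-tris(benzyloxy)phenyl]chroman-8-yl}chroman (2,3-trans in ring F; both C2 epimers), via oxocarbenium nitronate zwitterion 16 (not isolated)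
Conditions: SnCl4 (30 mol %), 4 Å MS, CH2Cl2, −40 °C to rt
Reagents that add atoms: none
Why: Proposed new method: SnCl4 binds the nitro group and makes C4 electrophilic enough to abstract hydride from the 1,5-related O1–CH2 group through a six-membered transition state, giving zwitterion 16 (ring E-stabilised oxocarbenium ion at C2, tin nitronate at C3), whose nitronate carbon then adds to C2 and forms the C2–C3 bond in an overall redox-neutral isomerisation that also delivers C4 at the methylene level. The closest known reaction type is the Lewis-acid-catalysed [1,5]-hydride shift/cyclisation (internal redox C–H functionalisation) of ortho-benzyloxybenzylidene malonates to 2-arylchroman-3,3-dicarboxylates, which is strongly accelerated by a substituent ortho to the benzyloxy group; the nitrovinyl acceptor is the new element, and it is argued from the higher intrinsic electrophilicity of nitrostyrenes over benzylidene malonates, from the reactivity of SnCl4-complexed nitroalkenes towards weak pi nucleophiles at low temperature and from the known transfer of hydride from C–H donors to activated nitroalkenes. Ring F closes in a 6-(enolexo)-endo-trig mode, with the C2=O1 bond endocyclic and the C3=N bond exocyclic. C2 and C3 are both created here: a chair-like closure with ring E and the nitro group equatorial, backed by equilibration at the acidic C3–H, should give the 2,3-trans relation, while the sense at C2 relative to the upper unit is left uncontrolled on purpose, because C3 is erased in step 11 and C2 is reset in step 12, so both diastereomers converge. The step needs site selectivity among the many benzylic C–H donors and chemoselectivity against ionisation of benzylic C–O bonds and of the interflavan bond: only the O1–CH2 group lies 1,5 to C4, the second ortho oxygen O5 carries a tosyl group that has no hydridic C–H (a benzyl group there would lead to the 4→6 isomer), the C8 flavanyl group twists O1–CH2 out of the ring D plane and holds it over C4, and the two sulfonates raise the electrophilicity of C4 while shutting down ipso protonation and Friedel–Crafts attack on ring D.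

**Step 11**
Reactants: 17 3-nitroflavan (both 2,3-trans diastereomers)
Product: 19 8-[(2S,4R)-7-benzyloxy-2-(4-benzyloxyphenyl)chroman-4-yl]-5,7-bis(tosyloxy)-2-[3,4,5-tris(benzyloxy)phenyl]chroman-3-one (C2 epimers in equilibrium), via potassium nitronate 18 (not isolated)
Conditions: KOt-Bu (1.05 equiv), THF, −78 °C; then DMDO, acetone, −78 to 0 °C
Reagents that add atoms: dimethyldioxirane CC1(C)OO1 (ketone oxygen); potassium tert-butoxide CC(C)(C)[O-].[K+] (potassium of intermediate 18 only)
Why: Oxidative Nef reaction in which dimethyldioxirane transfers oxygen to the C3=N bond of nitronate 18 and nitrite leaves, a cold and nearly neutral variant that spares benzyl ethers and tosylates; C3 becomes sp2 and C2 becomes epimerisable, so both diastereomers of 17 converge on 19.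

**Step 12**
Reactants: 19 flavan-3-one (C2 epimers in equilibrium)
Product: 20 (2R,3R)-8-[(2S,4R)-7-benzyloxy-2-(4-benzyloxyphenyl)chroman-4-yl]-5,7-bis(tosyloxy)-2-[3,4,5-tris(benzyloxy)phenyl]chroman-3-ol
Conditions: RuCl2[(S)-binap][(R,R)-dpen] (1 mol %), KOt-Bu (10 mol %), H2 (20 bar), i-PrOH–toluene, rt
Reagents that add atoms: none
Why: Noyori-type asymmetric hydrogenation with dynamic kinetic resolution, established for 2-alkyl-, 2-aryl- and 2-alkoxy-substituted cyclic ketones: the base epimerises C2 (its C–H is alpha to the ketone, benzylic and alpha to oxygen), the chiral ruthenium hydride should reduce the (2R) epimer faster and from the face opposite ring E, which sets (2R,3R) with the 2,3-cis relation, the catalyst antipode being assigned by analogy with 2-substituted cyclohexanones.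

**Step 13**
Reactants: 20 (2R,3R)-5,7-bis(tosyloxy)flavan-3-ol
Product: 21 (2R,3R)-8-[(2S,4R)-7-benzyloxy-2-(4-benzyloxyphenyl)chroman-4-yl]-2-[3,4,5-tris(benzyloxy)phenyl]chroman-3,5,7-triol
Conditions: KOH, THF–MeOH–H2O, 60 °C
Reagents that add atoms: none
Why: Alkaline hydrolysis of aryl sulfonates by attack at sulfur; with the ring B and ring E phenols still benzylated no quinone methide can form, so C2 of either unit should not epimerise.

**Step 14**
Reactants: 21 penta-O-benzyl ether
Product: 22 (2R,3R)-8-[(2S,4R)-7-hydroxy-2-(4-hydroxyphenyl)chroman-4-yl]-2-(3,4,5-trihydroxyphenyl)chroman-3,5,7-triol (CNP0220331.1)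
Conditions: H2 (1 atm), Pd(OH)2/C, THF–MeOH, rt
Reagents that add atoms: none
Why: Global hydrogenolysis of five benzyl ethers, the standard last step for benzylated flavan-3-ols and proanthocyanidins, under which the ring C and ring F benzylic C–O bonds and the interflavan bond persist.

**Compound list**

1 | 7-hydroxy-4H-chromen-4-one | O=C1C=COc2cc(O)ccc12 | starting material
2 | 7-(benzyloxy)-4H-chromen-4-one | O=C1C=COc2cc(OCc3ccccc3)ccc12 | intermediate
3 | 4-(benzyloxy)phenylboronic acid | OB(O)c1ccc(OCc2ccccc2)cc1 | starting material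
4 | (2S)-7-(benzyloxy)-2-[4-(benzyloxy)phenyl]chroman-4-one | C(c1ccccc1)Oc1ccc([C@@H]2CC(=O)c3ccc(OCc4ccccc4)cc3O2)cc1 | intermediate
5 | (2S,4S)-7-(benzyloxy)-2-[4-(benzyloxy)phenyl]chroman-4-ol (2,4-cis) | C(c1ccccc1)Oc1ccc([C@@H]2C[C@H](O)c3ccc(OCc4ccccc4)cc3O2)cc1 | intermediate
6 | 2,4,6-trihydroxybenzaldehyde | O=Cc1c(O)cc(O)cc1O | starting material
7 | (2S)-7-(benzyloxy)-2-[4-(benzyloxy)phenyl]chroman-4-yl cation (not isolated) | C(c1ccccc1)Oc1ccc([C@@H]2C[CH+]c3ccc(OCc4ccccc4)cc3O2)cc1 | intermediate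
8 | 3-[(2S,4R)-7-benzyloxy-2-(4-benzyloxyphenyl)chroman-4-yl]-2,4,6-trihydroxybenzaldehyde | C(c1ccccc1)Oc1ccc([C@@H]2C[C@@H](c3c(O)cc(O)c(C=O)c3O)c3ccc(OCc4ccccc4)cc3O2)cc1 | intermediate
9 | 3-[(2S,4R)-7-benzyloxy-2-(4-benzyloxyphenyl)chroman-4-yl]-2-hydroxy-4,6-bis(tosyloxy)benzaldehyde | C(c1ccccc1)Oc1ccc([C@@H]2C[C@@H](c3c(OS(=O)(=O)c4ccc(C)cc4)cc(OS(=O)(=O)c4ccc(C)cc4)c(C=O)c3O)c3ccc(OCc4ccccc4)cc3O2)cc1 | intermediate
10 | methyl 3,4,5-tris(benzyloxy)benzoate | COC(=O)c1cc(OCc2ccccc2)c(OCc2ccccc2)c(OCc2ccccc2)c1 | starting material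
11 | [3,4,5-tris(benzyloxy)phenyl]methanol | OCc1cc(OCc2ccccc2)c(OCc2ccccc2)c(OCc2ccccc2)c1 | intermediate
12 | 3,4,5-tris(benzyloxy)benzyl bromide | BrCc1cc(OCc2ccccc2)c(OCc2ccccc2)c(OCc2ccccc2)c1 | intermediate
13 | 3-[(2S,4R)-7-benzyloxy-2-(4-benzyloxyphenyl)chroman-4-yl]-4,6-bis(tosyloxy)-2-[3,4,5-tris(benzyloxy)benzyloxy]benzaldehyde | C(c1ccccc1)Oc1ccc([C@@H]2C[C@@H](c3c(OS(=O)(=O)c4ccc(C)cc4)cc(OS(=O)(=O)c4ccc(C)cc4)c(C=O)c3OCc3cc(OCc4ccccc4)c(OCc4ccccc4)c(OCc4ccccc4)c3)c3ccc(OCc4ccccc4)cc3O2)cc1 | intermediate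
14 | nitromethane | C[N+](=O)[O-] | starting material
15 | (E)-2-nitrovinyl analogue of 13 | C(c1ccccc1)Oc1ccc([C@@H]2C[C@@H](c3c(OS(=O)(=O)c4ccc(C)cc4)cc(OS(=O)(=O)c4ccc(C)cc4)c(/C=C/[N+](=O)[O-])c3OCc3cc(OCc4ccccc4)c(OCc4ccccc4)c(OCc4ccccc4)c3)c3ccc(OCc4ccccc4)cc3O2)cc1 | intermediate
16 | oxocarbenium nitronate zwitterion, drawn without the tin Lewis acid (not isolated) | C(c1ccccc1)Oc1ccc([C@@H]2C[C@@H](c3c(OS(=O)(=O)c4ccc(C)cc4)cc(OS(=O)(=O)c4ccc(C)cc4)c(CC=[N+]([O-])[O-])c3[O+]=Cc3cc(OCc4ccccc4)c(OCc4ccccc4)c(OCc4ccccc4)c3)c3ccc(OCc4ccccc4)cc3O2)cc1 | intermediate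
17 | 3-nitroflavan: (2S,4R)-7-benzyloxy-2-(4-benzyloxyphenyl)-4-{3-nitro-5,7-bis(tosyloxy)-2-[3,4,5-tris(benzyloxy)phenyl]chroman-8-yl}chroman; ring F 2,3-trans, (2R,3S) and (2S,3R) both present, hence no descriptor at these two centres | C(c1ccccc1)Oc1ccc([C@@H]2C[C@@H](c3c(OS(=O)(=O)c4ccc(C)cc4)cc(OS(=O)(=O)c4ccc(C)cc4)c4c3OC(c3cc(OCc5ccccc5)c(OCc5ccccc5)c(OCc5ccccc5)c3)C([N+](=O)[O-])C4)c3ccc(OCc4ccccc4)cc3O2)cc1 | intermediate
18 | potassium nitronate of 17 (not isolated) | C(c1ccccc1)Oc1ccc([C@@H]2C[C@@H](c3c(OS(=O)(=O)c4ccc(C)cc4)cc(OS(=O)(=O)c4ccc(C)cc4)c4c3OC(c3cc(OCc5ccccc5)c(OCc5ccccc5)c(OCc5ccccc5)c3)C(=[N+]([O-])[O-])C4)c3ccc(OCc4ccccc4)cc3O2)cc1.[K+] | intermediate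
19 | 8-[(2S,4R)-7-benzyloxy-2-(4-benzyloxyphenyl)chroman-4-yl]-5,7-bis(tosyloxy)-2-[3,4,5-tris(benzyloxy)phenyl]chroman-3-one; C2 labile, no descriptor | C(c1ccccc1)Oc1ccc([C@@H]2C[C@@H](c3c(OS(=O)(=O)c4ccc(C)cc4)cc(OS(=O)(=O)c4ccc(C)cc4)c4c3OC(c3cc(OCc5ccccc5)c(OCc5ccccc5)c(OCc5ccccc5)c3)C(=O)C4)c3ccc(OCc4ccccc4)cc3O2)cc1 | intermediate
20 | (2R,3R)-8-[(2S,4R)-7-benzyloxy-2-(4-benzyloxyphenyl)chroman-4-yl]-5,7-bis(tosyloxy)-2-[3,4,5-tris(benzyloxy)phenyl]chroman-3-ol | C(c1ccccc1)Oc1ccc([C@@H]2C[C@@H](c3c(OS(=O)(=O)c4ccc(C)cc4)cc(OS(=O)(=O)c4ccc(C)cc4)c4c3O[C@H](c3cc(OCc5ccccc5)c(OCc5ccccc5)c(OCc5ccccc5)c3)[C@H](O)C4)c3ccc(OCc4ccccc4)cc3O2)cc1 | intermediate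
21 | (2R,3R)-8-[(2S,4R)-7-benzyloxy-2-(4-benzyloxyphenyl)chroman-4-yl]-2-[3,4,5-tris(benzyloxy)phenyl]chroman-3,5,7-triol | C(c1ccccc1)Oc1ccc([C@@H]2C[C@@H](c3c(O)cc(O)c4c3O[C@H](c3cc(OCc5ccccc5)c(OCc5ccccc5)c(OCc5ccccc5)c3)[C@H](O)C4)c3ccc(OCc4ccccc4)cc3O2)cc1 | intermediate
22 | (2R,3R)-8-[(2S,4R)-7-hydroxy-2-(4-hydroxyphenyl)chroman-4-yl]-2-(3,4,5-trihydroxyphenyl)chroman-3,5,7-triol (CNP0220331.1) | Oc1ccc([C@@H]2C[C@@H](c3c(O)cc(O)c4c3O[C@H](c3cc(O)c(O)c(O)c3)[C@H](O)C4)c3ccc(O)cc3O2)cc1 | target

Total step count: 14. Longest linear sequence: 12 (steps 1–5 and 8–14).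

**Steps most likely to fail**

**1. Step 10 (Proposed new method).**
- Hydride transfer to the nitrovinyl carbon may be slower than Lewis-acid ionisation of the O1–CH2 bond, which would cost the ring E benzyl group.
- The oxocarbenium ion may also be intercepted by a second 1,5-hydride shift from the upper C4–H before the nitronate closes. This would endanger the upper C4 configuration.
- The fallback uses known chemistry that builds ring F from the other side. It sets out from 9 and 11 and comes back at 17.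
- Alcohol 11 is oxidised with MnO2 to 3,4,5-tris(benzyloxy)benzaldehyde F1.
- Henry condensation of F1 with 14 gives (E)-1,2,3-tris(benzyloxy)-5-(2-nitrovinyl)benzene F2.
- A DABCO-mediated oxa-Michael/Henry/dehydration cascade of salicylaldehyde 9 with F2 gives the 2-aryl-3-nitro-2H-chromene F3.
- Conjugate reduction of F3 with NaBH4 gives 17.

**2. Step 12.**
- Discrimination between the interconverting C2 epimers may be poor, because the remote upper-unit stereocentres can be mismatched with the catalyst.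
- Reduction of the hindered ketone may also be slower than base-induced decay.
- The fallback sets out from 19 and comes back at 20.
- Substrate-controlled reduction with LiBH(s-Bu)3 in THF at −78 °C attacks each C2 epimer opposite ring E. It gives 20 together with the (2S,3S)-configured 2,3-cis alcohol F4.
- The two are diastereomers because of the upper unit, so they can be separated by chromatography.
- F4 is oxidised with Dess–Martin periodinane back to 19, re-equilibrated with Et3N and recycled.

**3. Step 4.**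
- Facial selectivity at upper C4 may be poor.
- Proton loss to the flav-3-ene or self-alkylation of ring A may compete.
- The fallback sets out from 5 and 6 and comes back at 8.
- Mitsunobu etherification (PPh3, DIAD, THF) of the 2,4-cis alcohol 5 with the most acidic, non-chelated 4-OH of 6 proceeds with inversion. It gives the 2,4-trans aryl ether 4-{[(2S,4R)-7-benzyloxy-2-(4-benzyloxyphenyl)chroman-4-yl]oxy}-2,6-dihydroxybenzaldehyde F5.
- A Lewis-acid-promoted O-to-C rearrangement (BF3·OEt2, CH2Cl2, −78 °C) through a contact ion pair returns the flavanyl group to the adjacent ring carbon on the same face and gives 8.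

**Further compounds**
F1 | step 10 | 3,4,5-tris(benzyloxy)benzaldehyde | O=Cc1cc(OCc2ccccc2)c(OCc2ccccc2)c(OCc2ccccc2)c1
F2 | step 10 | (E)-1,2,3-tris(benzyloxy)-5-(2-nitrovinyl)benzene | [O-][N+](=O)/C=C/c1cc(OCc2ccccc2)c(OCc2ccccc2)c(OCc2ccccc2)c1
F3 | step 10 | 8-[(2S,4R)-7-benzyloxy-2-(4-benzyloxyphenyl)chroman-4-yl]-3-nitro-5,7-bis(tosyloxy)-2-[3,4,5-tris(benzyloxy)phenyl]-2H-chromene (C2 not controlled) | C(c1ccccc1)Oc1ccc([C@@H]2C[C@@H](c3c(OS(=O)(=O)c4ccc(C)cc4)cc(OS(=O)(=O)c4ccc(C)cc4)c4c3OC(c3cc(OCc5ccccc5)c(OCc5ccccc5)c(OCc5ccccc5)c3)C([N+](=O)[O-])=C4)c3ccc(OCc4ccccc4)cc3O2)cc1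
F4 | step 12 | (2S,3S)-8-[(2S,4R)-7-benzyloxy-2-(4-benzyloxyphenyl)chroman-4-yl]-5,7-bis(tosyloxy)-2-[3,4,5-tris(benzyloxy)phenyl]chroman-3-ol | C(c1ccccc1)Oc1ccc([C@@H]2C[C@@H](c3c(OS(=O)(=O)c4ccc(C)cc4)cc(OS(=O)(=O)c4ccc(C)cc4)c4c3O[C@@H](c3cc(OCc5ccccc5)c(OCc5ccccc5)c(OCc5ccccc5)c3)[C@@H](O)C4)c3ccc(OCc4ccccc4)cc3O2)cc1
F5 | step 4 | 4-{[(2S,4R)-7-benzyloxy-2-(4-benzyloxyphenyl)chroman-4-yl]oxy}-2,6-dihydroxybenzaldehyde | C(c1ccccc1)Oc1ccc([C@@H]2C[C@@H](Oc3cc(O)c(C=O)c(O)c3)c3ccc(OCc4ccccc4)cc3O2)cc1
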